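What is left of the left-handed substrate in the south run, 21.5% at 8.00 min, is where I would start your quick number, and from it I reckon how far a charge of coupling partner carries. Here is what we have.

all flasks: free catalyst 1 mol%

|  | left-handed substrate | right-handed substrate | coupling partner | remark | time |
|---|---|---|---|---|---|
| south | 1.5 M | 1.5 M | 0.60 equiv | run made earlier |  |
| east | 0.50 M | 0.50 M | 0.60 equiv | run made earlier |  |
| beta | 1.0 M | 1.0 M | 0.600 equiv |  | 25 min |
| theta | 1.0 M | 1.0 M | 1.20 equiv |  | 25 min |

| run | time / min | right-handed substrate / % | left-handed substrate / % | left-handed product / % |
|---|---|---|---|---|
| south | 0.500 | 50.0 | 38.7 | 11.2 |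
| south | 1.33 | 49.7 | 30.7 | 19.9 |
| south | 2.50 | 49.3 | 25.8 | 24.8 |
| south | 4.00 | 49.4 | 23.5 | 26.2 |
| south | 5.00 | 49.5 | 23.1 | 28.2 |
| south | 8.00 | 49.3 | 21.5 | 28.5 |
| east | 0.500 | 49.4 | 48.5 | 1.6 |
| east | 1.33 | 49.8 | 45.3 | 4.6 |
| east | 2.50 | 49.8 | 43.2 | 6.7 |
| east | 4.00 | 50.0 | 39.7 | 10.3 |
| east | 5.00 | 49.3 | 38.4 | 11.4 |
| east | 8.00 | 49.5 | 35.2 | 14.6 |

(standard deviation of a reading: 0.3 percentage points)

- free catalyst is single-handed; left-handed substrate and right-handed substrate are mirror images of each other, charged as a racemate, each of them at the stated concentration
- an excess is below zero if the other one leads

1. which one finishes higher in excess of right-handed substrate over left-handed substrate among what is left of the two ("neither" within 2 percentage points) (beta / theta / neither)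
2. excess of right-handed substrate over left-handed substrate among what is left of the two at the end, beta
3. excess of right-handed substrate over left-handed substrate among what is left of the two at the end, theta

The single-handed free catalyst takes the left-handed substrate, while the right-handed substrate stays near 49.3%, so the excess counts left-handed substrate consumed. In south the partner charge equals 30.0% of both substrates, and the left-handed product reads 28.5%. I call product made per partner charged, on that scale, the partner yield 95.0%.

Now the other end, time. South's first product reading is 7.00 times east's, but east's 1.6% carries a scatter of 0.3 percentage points, so I take as a rough rule the 9.00 that the square of concentration gives. So I expect beta at 1.0 M to take 2.25 times as long as south, which puts south's last reading at 18.0 min in beta, earlier than 25 min.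

I therefore expect beta to end on its stoichiometry, with the partner as limiting reagent. My reckoning leaves 21.5% of left-handed substrate and an excess of 39.3%. In theta the yield allows 57.0% of product against 50.0% of left-handed substrate charged, so this count sets no stop short of an excess of 100%, and how near theta comes to that is a question of time.

Your forecast says theta, with 41% for beta and 90% for theta, on the ground that in beta “the partner runs out”. My beta lies a little lower, and I keep your order.

The flask gives theta, with 38.7% in beta and 87.6% in theta.

    coupling partner + free catalyst + left-handed substrate → free catalyst + left-handed product (k = 49.0 /M²/min)
    coupling partner + free catalyst → spent catalyst B (k = 0.0270 /M/min)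
    free catalyst → spent catalyst A (k = 0.0260 /min)
    coupling partner → decomposed reagent (k = 0.00950 /min)
    coupling partner + free catalyst + right-handed substrate → free catalyst + right-handed product (k = 0.750 /M²/min)

In beta the making of left-handed product had 82% of its turnover up to 25 min behind it by 5.00 min, and at 25.0 min the partner stood at 0.76% of its charge, with a partner yield of 94.0% against the carried 95.0%. In theta that step was still running at 25.0 min, with 12% of the partner and 3.17% of left-handed substrate there.

For the neighbour of beta charged with 2.40 equiv of partner, the yield allows 114% of product against 50.0% of left-handed substrate charged, so the same reckoning gives an excess of 100%. The computed flask gives 99.9%.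

The runs were generated by integration from invented constants, noise included.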